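The ratio I started from was D over Z, summed over the readings of both earlier runs. I called it the split, the selectivity factor of two side-by-side paths from L and X: 0.346.

| flask | L | X | remark | time |
|---|---|---|---|---|
| violet | 46 mM | 32.2 mM | the very flask that is asked about, followed so far |  |
| grey | 69 mM | 32.2 mM | run made earlier |  |
| flask | 46 mM | 32.2 mM |  | 20 h |

| run | time / h | D / % | Z / % |
|---|---|---|---|
| violet | 1.00 | 10 | 19 |
| violet | 2.00 | 11 | 32 |
| violet | 3.00 | 14 | 39 |
| violet | 4.00 | 14 | 40 |
| grey | 4.00 | 9 | 35 |
| grey | 8.00 | 11 | 35 |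
| grey | 10.0 | 12 | 36 |
| grey | 15.0 | 12 | 33 |

(scatter of a reading: 2 percentage points)

1. share of D in D plus Z at 6.0 min
2. share of D in D plus Z at 20 h

- the earlier runs were read with a standard deviation of 2 percentage points
- a reading or a percentage of Z counts all its forms, free or not

As a reading, that split made D a share of 25.7 % of D plus Z, and I held this share flat from the start. Then I drew the violet curve of D plus Z. It read 29.0 % of the L charged after 1.00 h and bent to a reading of 54.0 % after 4.00 h. I took its level from the charges: X was the limiting reagent, with less X charged than L, so the ceiling was 70.0 % of L. The grey run checked this, reading 48.0 % after 10.0 h against its ceiling of 46.7 %. At the violet ceiling my share put D at 18.0 % and Z at 52.0 %.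

The forecast gave 31 % at 6.0 min (range 20 % to 46 %) and 27 % at 20 h (range 22 % to 33 %). Early on it stood higher than my share, on a hint of “D being favoured at high X”.

The flask gave 24.9 % at 6.0 min and 22.3 % at 20 h. Between 10.0 h and 20.0 h, D went from 15.5 % to 14.9 % while Z went from 49.3 % to 51.7 %. The split laid on Z gave D 11.3 % after 2.00 h, where the flask held 11.1 %, but 17.9 % after 20.0 h, where it held 14.9 %.

    L + X ⇌ Z (K = 36.0 M⁻¹, k = 0.00328 M⁻¹ s⁻¹)
    L + X ⇌ D (K = 194 M⁻¹, k = 0.00107 M⁻¹ s⁻¹)
    E ⇌ Z, rate k3*(cs3 - [Z]) while solid is left; crystals form when [Z] > cs3 (solubility = 0.660 mM, k = 0.00274 s⁻¹)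
    2 L → G (k = 8.79 × 10⁻⁷ M⁻¹ s⁻¹)

In the neighbour flask with 180 mM of L, the split gave a share of 25.7 % and, at a ceiling of 17.9 % of the L charged, D 4.60 % of that L. That flask gave a share of 24.8 % at 6.0 min and 21.7 % at 20 h, and at 20 h it held D 3.86 % of its L.

The readings are calculated for an exercise, noise included.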